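**Retrosynthetic overview**

1. Ring-D allyl groups ⇒ ethenolysis of one internal alkene: eugenol (1) is first dimerised by self-metathesis to bisphenol 2, and the route then runs in two directions from this core.
2. C9–O ether ⇒ O-alkylation of 2 with (E)-1,3-dichloropropene (3) (mono-ether 4, then bis-ether 5); C7–aryl bond ⇒ Suzuki coupling of 5 with guaiacyl boronate 6 (mono-coupled 7, then bis(4-hydroxystyrene) 8).
3. Ring A ⇒ a second eugenol unit, taken as its dearomatised ortho-quinone monoketal 9.
4. Key disconnection: C3–C3a and O1–C2 of both dihydrofurans ⇒ 8 + 2 × 9, one catalytic asymmetric double [3+2] annulation (mono-adduct 10, then bis-adduct 11) that sets all four stereocentres.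
5. Ring order: no ring is made before that step; the two 2,3-dihydrofuran rings (ring B of each half) close in the same operation; ethenolysis of 11 then gives two molecules of target 12.

Which enantiomer of the acid of step 5 gives the (2S,3R) series is to be established on the first run.

**Route**

Step 1
Reactants: 1 eugenol (4-allyl-2-methoxyphenol), two molecules
Product: 2 (E)-4,4'-(but-2-ene-1,4-diyl)bis(2-methoxyphenol)
Conditions: second-generation Grubbs catalyst RuCl2(=CHPh)(PCy3)(H2IMes) (0.5 mol %), 1,4-benzoquinone (2 mol %), CH2Cl2, 40 °C, N2 sweep; crystallise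
Reagents that add atoms: none
Why: Olefin cross-metathesis (self-metathesis) of the terminal allyl group is driven by loss of ethylene and tolerates the free phenol, benzoquinone holds back ruthenium hydride isomerisation to isoeugenol, and the alkene geometry does not matter because this alkene is cleaved again in step 6.

Step 2
Reactants: 2 (E)-4,4'-(but-2-ene-1,4-diyl)bis(2-methoxyphenol); 3 (E)-1,3-dichloropropene (3 equiv)
Product: 5 (E)-1,4-bis{4-[(E)-3-chloroallyloxy]-3-methoxyphenyl}but-2-ene, via mono(3-chloroallyl) ether 4 (not isolated)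
Conditions: K2CO3 (3 equiv), DMF, 50 °C
Reagents that add atoms: none
Why: Williamson ether synthesis, in which each phenoxide displaces the allylic chloride of 3 by SN2 while the vinylic C–Cl bond is inert, so the E-chloroalkene is carried over unchanged.

Step 3
Reactants: 5 (E)-1,4-bis{4-[(E)-3-chloroallyloxy]-3-methoxyphenyl}but-2-ene; 6 2-methoxy-4-(4,4,5,5-tetramethyl-1,3,2-dioxaborolan-2-yl)phenol (2.4 equiv)
Product: 8 (E)-1,4-bis{4-[(E)-3-(4-hydroxy-3-methoxyphenyl)allyloxy]-3-methoxyphenyl}but-2-ene, via mono-coupled alkenyl chloride 7 (not isolated)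
Conditions: Pd(OAc)2 (4 mol %), SPhos (8 mol %), K3PO4 (6 equiv), THF/H2O 10:1, 45 °C
Reagents that add atoms: none
Why: Suzuki–Miyaura coupling of the alkenyl chlorides with retention of E geometry, in which zerovalent palladium with the bulky biarylphosphine inserts into C(sp2)–Cl at a temperature that leaves the allylic aryl ether alone, the unprotected phenol of 6 is tolerated as its phenoxide, and the central 1,2-dialkyl alkene is a much poorer Heck and isomerisation partner than a terminal allyl group would be.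

Step 4
Reactants: 1 eugenol
Product: 9 4-allyl-6,6-dimethoxycyclohexa-2,4-dien-1-one
Conditions: PhI(OAc)2 (1.05 equiv), MeOH, −10 °C, 15 min; cold NaHCO3 wash; used at once as a CH2Cl2 solution kept below −20 °C
Reagents that add atoms: methanol, CO
Why: Oxidative dearomatisation of a 2-methoxyphenol by the trivalent iodine reagent in methanol (masked ortho-benzoquinone formation), in which methanol adds to the ring carbon that already carries the methoxy group because that position best stabilises the aryloxenium intermediate; no stereocentre is formed.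

Step 5
Reactants: 8 (E)-1,4-bis{4-[(E)-3-(4-hydroxy-3-methoxyphenyl)allyloxy]-3-methoxyphenyl}but-2-ene; 9 4-allyl-6,6-dimethoxycyclohexa-2,4-dien-1-one (two molecules react; 3 equiv used)
Product: 11 (E)-1,4-bis{4-[((2S,3R)-5-allyl-2-(4-hydroxy-3-methoxyphenyl)-7-methoxy-2,3-dihydro-1-benzofuran-3-yl)methoxy]-3-methoxyphenyl}but-2-ene, via mono-adduct 10 (not isolated)
Conditions: 3,3'-bis(2,4,6-triisopropylphenyl)-1,1'-binaphthyl-2,2'-diyl N-triflylphosphoramide (20 mol %; the enantiomer that delivers the (2S,3R) series), 5 Å molecular sieves, CH2Cl2/toluene 1:1, −60 → −30 °C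
Reagents that add atoms: none
Why: Proposed new method: the strong chiral Brønsted acid ionises the ketal of 9 to a 4-allyl-2-methoxyphenoxenium ion paired with the chiral phosphoramidate, the β-carbon (C8) of each 4-hydroxystyrene, held to the anion through its phenol O–H, attacks the only unsubstituted ortho carbon, the dienone re-aromatises and its oxygen closes onto the resulting para-quinone methide carbon, so C3 is set by anion-controlled facial attack and C2 ends trans to it because this ring closure is reversible; the closest known reaction types are the Brønsted-acid-promoted formal [3+2] coupling of quinone monoacetals with styrenes and chiral-phosphoric-acid-catalysed [3+2] annulations of quinone monoimines and imine ketals with hydroxystyrenes, and both 2,3-dihydrofuran rings with all four stereocentres form in this single operation.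

Step 6
Reactants: 11 (E)-1,4-bis{4-[((2S,3R)-5-allyl-2-(4-hydroxy-3-methoxyphenyl)-7-methoxy-2,3-dihydro-1-benzofuran-3-yl)methoxy]-3-methoxyphenyl}but-2-ene
Product: 12 4-[(2S,3R)-5-allyl-3-[(4-allyl-2-methoxyphenoxy)methyl]-7-methoxy-2,3-dihydro-1-benzofuran-2-yl]-2-methoxyphenol (CNP0138854.1; two molecules per molecule of 11)
Conditions: ethylene (5 bar), second-generation Hoveyda–Grubbs catalyst RuCl2(=CH-C6H4-2-OiPr)(H2IMes) (5 mol %), 1,4-benzoquinone (10 mol %), CH2Cl2, 35 °C
Reagents that add atoms: ethylene, C=C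
Why: Ethenolysis (cross-metathesis with ethylene) cleaves the only internal alkene so that each half of 11 leaves as one molecule of 12 with a new terminal allyl group, excess ethylene keeps all allyl groups terminal, and the stereocentres are remote from the reacting alkene and untouched.

**Compound list**

1 | eugenol (4-allyl-2-methoxyphenol) | C=CCc1ccc(O)c(OC)c1 | starting material
2 | (E)-4,4'-(but-2-ene-1,4-diyl)bis(2-methoxyphenol) | COc1cc(C/C=C/Cc2ccc(O)c(OC)c2)ccc1O | intermediate
3 | (E)-1,3-dichloropropene | ClC/C=C/Cl | starting material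
4 | 4-[(E)-4-{4-[(E)-3-chloroallyloxy]-3-methoxyphenyl}but-2-enyl]-2-methoxyphenol (mono-ether, not isolated) | COc1cc(C/C=C/Cc2ccc(OC/C=C/Cl)c(OC)c2)ccc1O | intermediate
5 | (E)-1,4-bis{4-[(E)-3-chloroallyloxy]-3-methoxyphenyl}but-2-ene | COc1cc(C/C=C/Cc2ccc(OC/C=C/Cl)c(OC)c2)ccc1OC/C=C/Cl | intermediate
6 | 2-methoxy-4-(4,4,5,5-tetramethyl-1,3,2-dioxaborolan-2-yl)phenol | COc1cc(B2OC(C)(C)C(C)(C)O2)ccc1O | starting material
7 | 4-[(E)-3-{4-[(E)-4-{4-[(E)-3-chloroallyloxy]-3-methoxyphenyl}but-2-enyl]-2-methoxyphenoxy}prop-1-enyl]-2-methoxyphenol (mono-coupled, not isolated) | COc1cc(/C=C/COc2ccc(C/C=C/Cc3ccc(OC/C=C/Cl)c(OC)c3)cc2OC)ccc1O | intermediate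
8 | (E)-1,4-bis{4-[(E)-3-(4-hydroxy-3-methoxyphenyl)allyloxy]-3-methoxyphenyl}but-2-ene | COc1cc(/C=C/COc2ccc(C/C=C/Cc3ccc(OC/C=C/c4ccc(O)c(OC)c4)c(OC)c3)cc2OC)ccc1O | intermediate
9 | 4-allyl-6,6-dimethoxycyclohexa-2,4-dien-1-one | C=CCC1=CC(OC)(OC)C(=O)C=C1 | intermediate
10 | mono-adduct (not isolated): one arm is the (2S,3R)-dihydrobenzofuran as in 11, the other arm is still the (E)-3-(4-hydroxy-3-methoxyphenyl)allyl ether | COc1cc(C/C=C/Cc2ccc(OC[C@H]3c4cc(CC=C)cc(OC)c4O[C@@H]3c3ccc(O)c(OC)c3)c(OC)c2)ccc1OC/C=C/c1ccc(O)c(OC)c1 | intermediate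
11 | (E)-1,4-bis{4-[((2S,3R)-5-allyl-2-(4-hydroxy-3-methoxyphenyl)-7-methoxy-2,3-dihydro-1-benzofuran-3-yl)methoxy]-3-methoxyphenyl}but-2-ene | COc1cc(C/C=C/Cc2ccc(OC[C@H]3c4cc(CC=C)cc(OC)c4O[C@@H]3c3ccc(O)c(OC)c3)c(OC)c2)ccc1OC[C@H]1c2cc(CC=C)cc(OC)c2O[C@@H]1c1ccc(O)c(OC)c1 | intermediate
12 | 4-[(2S,3R)-5-allyl-3-[(4-allyl-2-methoxyphenoxy)methyl]-7-methoxy-2,3-dihydro-1-benzofuran-2-yl]-2-methoxyphenol (2,3-trans) | C=CCc1ccc(OC[C@H]2c3cc(CC=C)cc(OC)c3O[C@@H]2c2ccc(O)c(OC)c2)c(OC)c1 | target

**Step count and risks**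

Total step count: 6. Longest linear sequence: 5 steps (1 → 2 → 5 → 8 → 11 → 12); ketal 9 is a one-step branch from 1.

Most likely to fail, first: step 5. The asymmetric induction is unproven, 9 can dimerise by Diels–Alder reaction, and the acid can cleave the cinnamyl aryl ethers of 8. Any meso diastereomer of 11 is unlikely to be separable and lowers the ee of 12 to the per-arm selectivity. The fallback sets out from 8 and 1 and comes back at 12. It drops the dearomatised donor and the chiral acid and makes the same two rings by one-electron phenol cross-coupling: Ag2O (4.5 equiv) with 1 (10 equiv) in CH2Cl2/acetone at 20 °C in the dark. This gives the trans,trans bis-adduct without absolute control, that is 11 together with the meso (2S,3R,2'R,3'S) bis-adduct F1 and the enantiomeric (2R,3S,2'R,3'S) bis-adduct F2. The mixture is taken through the ethenolysis conditions of step 6 to give 12 with the (2R,3S)-enantiomer of the target F3, and 12 is isolated by preparative chromatography on a chiral stationary phase (supercritical CO2/MeOH).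

Second: step 4. Ketal 9 may dimerise before use or resist ionisation. The fallback sets out from 1 and comes back at 11. PhI(OAc)2 in CH2Cl2 at −78 °C without methanol acetoxylates 1 to the racemic ortho-quinol acetate (3-allyl-1-methoxy-6-oxocyclohexa-2,4-dien-1-yl) acetate F4. Its acetate leaves far more readily, so the milder parent BINOL-derived phosphoric acid, of the handedness that delivers 11, suffices. F4 replaces 9 in the annulation with 8 and its stereocentre is lost on ionisation.

Third: step 3. Zerovalent palladium may ionise the cinnamyl aryl ether as it forms. The fallback sets out from 2 and comes back at 8, and it avoids palladium at the allylic ether stage. Commercial ethyl ferulate is silylated (TBSCl, imidazole, DMF) to ethyl (E)-3-[4-(tert-butyldimethylsilyloxy)-3-methoxyphenyl]prop-2-enoate F5. Reduction with iBu2AlH in CH2Cl2 at −78 °C gives (E)-3-[4-(tert-butyldimethylsilyloxy)-3-methoxyphenyl]prop-2-en-1-ol F6. Double Mitsunobu etherification of 2 with F6 (PPh3, diisopropyl azodicarboxylate, THF, 0 °C) gives the bis(silyl ether) of 8 F7, and Bu4NF in THF at 0 °C releases 8.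

**Further compounds**

F1 | step 5 | (E)-1,4-bis-adduct with one (2S,3R) and one (2R,3S) dihydrobenzofuran unit (meso diastereomer of 11) | COc1cc(C/C=C/Cc2ccc(OC[C@H]3c4cc(CC=C)cc(OC)c4O[C@@H]3c3ccc(O)c(OC)c3)c(OC)c2)ccc1OC[C@@H]1c2cc(CC=C)cc(OC)c2O[C@H]1c1ccc(O)c(OC)c1
F2 | step 5 | (2R,3S,2'R,3'S) enantiomer of 11 | COc1cc(C/C=C/Cc2ccc(OC[C@@H]3c4cc(CC=C)cc(OC)c4O[C@H]3c3ccc(O)c(OC)c3)c(OC)c2)ccc1OC[C@@H]1c2cc(CC=C)cc(OC)c2O[C@H]1c1ccc(O)c(OC)c1
F3 | step 5 | 4-[(2R,3S)-5-allyl-3-[(4-allyl-2-methoxyphenoxy)methyl]-7-methoxy-2,3-dihydro-1-benzofuran-2-yl]-2-methoxyphenol (enantiomer of 12) | C=CCc1ccc(OC[C@@H]2c3cc(CC=C)cc(OC)c3O[C@H]2c2ccc(O)c(OC)c2)c(OC)c1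
F4 | step 4 | (3-allyl-1-methoxy-6-oxocyclohexa-2,4-dien-1-yl) acetate (racemic) | C=CCC1=CC(OC)(OC(C)=O)C(=O)C=C1
F5 | step 3 | ethyl (E)-3-[4-(tert-butyldimethylsilyloxy)-3-methoxyphenyl]prop-2-enoate | CCOC(=O)/C=C/c1ccc(O[Si](C)(C)C(C)(C)C)c(OC)c1
F6 | step 3 | (E)-3-[4-(tert-butyldimethylsilyloxy)-3-methoxyphenyl]prop-2-en-1-ol | OC/C=C/c1ccc(O[Si](C)(C)C(C)(C)C)c(OC)c1
F7 | step 3 | (E)-1,4-bis{4-[(E)-3-(4-(tert-butyldimethylsilyloxy)-3-methoxyphenyl)allyloxy]-3-methoxyphenyl}but-2-ene | COc1cc(/C=C/COc2ccc(C/C=C/Cc3ccc(OC/C=C/c4ccc(O[Si](C)(C)C(C)(C)C)c(OC)c4)c(OC)c3)cc2OC)ccc1O[Si](C)(C)C(C)(C)C
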